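**Plan**
- The target, 5-hydroxy-2-(2-hydroxy-4,5-dimethoxyphenyl)-6,7,8-trimethoxychromen-4-one, has no stereocentre, so no stereochemistry has to be set.
- Retrosynthesis: the 5-OH is first traced back to a 5-OMe. Ring B is then cut at C5'–C6', C1'–C2' and C2'–C3' into a 2-ethynylchromone, a methoxy(1-methoxyvinyl)carbene on chromium and one CO.
- Enabling feature: in ring B the 2'-OH is para to the 5'-OMe, C1' (bonded to chromone C2) is ortho to that OH, C4' bears OMe and C3'/C6' bear H. This is exactly the 4-methoxyphenol pattern that an alkenyl(methoxy)carbene, a terminal alkyne and CO assemble.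
- The ethynyl group goes back to a formyl and then a methyl group at C2. Ring C is cut at O1–C2 and C2–C3 into an o-hydroxyacetophenone and ethyl acetate, and the acetophenone goes back to 1,2,3,4-tetramethoxybenzene.
- Forward: ring A is bought, oxygenated and acetylated (steps 1–2), ring C is closed (step 3), CH3 becomes C≡CH (steps 4–5), the carbene is made separately (step 6), ring B is built last (step 7) and the 5-OMe is cleaved (step 8).

Key step: step 7

Remark: 1,2,3,4-tetramethoxybenzene, methyl vinyl ether and Cr(CO)6 are taken as purchased. In the SMILES, CO ligands on chromium are drawn as Cr=C=O. The η6 bond of the Cr(CO)3 group to ring B in the arene complex of step 7 cannot be drawn, so that complex is written as the arene and the Cr(CO)3 fragment joined by a dot.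

**Step 1**
Reactants: 1 1,2,3,4-tetramethoxybenzene
Product: 4 2,3,4,5-tetramethoxyphenol, via 2,3,4,5-tetramethoxyphenyllithium 2 (not isolated), via dimethyl arylboronate 3 (not isolated)
Conditions: n-BuLi, TMEDA, THF, 0 °C; B(OMe)3, −78 °C → rt; AcOH, 30% H2O2, 0 °C
Reagents that add atoms: hydrogen peroxide, OO
Why: Directed ortho-lithiation next to a methoxy group (the two free ring positions of 1 are equivalent by symmetry), trapping with B(OMe)3 and oxidative 1,2-shift of the aryl group from boron to oxygen is the standard lithiation–borylation–oxidation route to phenols.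

**Step 2**
Reactants: 4 2,3,4,5-tetramethoxyphenol
Product: 5 1-(2-hydroxy-3,4,5,6-tetramethoxyphenyl)ethanone
Conditions: AcOH, BF3·OEt2, 80 °C; then H2O
Reagents that add atoms: acetic acid, CC(=O)O
Why: BF3-promoted Friedel–Crafts acetylation (O-acetylation and Fries-type migration) can occur only at the single unsubstituted carbon of 4, which is ortho to the hydroxyl, and the product is held as its difluoroboron chelate until aqueous work-up.

**Step 3**
Reactants: 5 1-(2-hydroxy-3,4,5,6-tetramethoxyphenyl)ethanone
Product: 7 5,6,7,8-tetramethoxy-2-methylchromen-4-one, via aryl butane-1,3-dione 6 (not isolated)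
Conditions: NaH, EtOAc, THF, 65 °C; then AcOH, cat. H2SO4, 60 °C
Reagents that add atoms: ethyl acetate, CCOC(C)=O
Why: Crossed Claisen condensation of the acetophenone enolate with ethyl acetate gives the 1,3-diketone, whose acid-catalysed cyclodehydration (phenol oxygen onto the terminal carbonyl, then loss of water) closes ring C, the classical 2-methylchromone synthesis.

**Step 4**
Reactants: 7 5,6,7,8-tetramethoxy-2-methylchromen-4-one
Product: 8 5,6,7,8-tetramethoxy-4-oxo-4H-chromene-2-carbaldehyde
Conditions: SeO2, xylene, 140 °C
Reagents that add atoms: selenium dioxide, O=[Se]=O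
Why: Riley oxidation with SeO2 attacks the 2-methyl group, which is activated as the vinylogous α-position of the pyranone carbonyl, and is the established way from 2-methylchromones to chromone-2-carbaldehydes.

**Step 5**
Reactants: 8 5,6,7,8-tetramethoxy-4-oxo-4H-chromene-2-carbaldehyde
Product: 9 2-ethynyl-5,6,7,8-tetramethoxychromen-4-one
Conditions: dimethyl (1-diazo-2-oxopropyl)phosphonate, K2CO3, MeOH, 0 °C → rt
Reagents that add atoms: dimethyl (1-diazo-2-oxopropyl)phosphonate (Ohira–Bestmann reagent), COP(=O)(OC)C(=[N+]=[N-])C(C)=O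
Why: Seyferth–Gilbert homologation in the Ohira–Bestmann variant, in which methanolysis of the acetyl group frees the diazomethylphosphonate anion, which adds to the aldehyde, expels dimethyl phosphate and loses N2 with a 1,2-hydride shift to the terminal alkyne, under conditions mild enough for a 2-substituted chromone.

**Step 6**
Reactants: 10 methyl vinyl ether; 11 chromium hexacarbonyl, Cr(CO)6
Product: 14 pentacarbonyl[methoxy(1-methoxyvinyl)carbene]chromium, via 1-methoxyvinyllithium 12 (not isolated), via lithium acylchromate 13 (not isolated)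
Conditions: t-BuLi, THF, −78 → 0 °C; Cr(CO)6, Et2O, 0 °C → rt; Me3OBF4, CH2Cl2, 0 °C
Reagents that add atoms: trimethyloxonium tetrafluoroborate, C[O+](C)C.F[B-](F)(F)F
Why: Fischer carbene synthesis, in which α-lithiation of the enol ether, addition of the vinyllithium to a CO ligand of zerovalent Cr(CO)6 and O-methylation of the acylchromate with the hard methylating agent Me3OBF4 give the alkenyl(methoxy)carbene, as known for other α-alkoxyalkenyllithiums.

**Step 7**
Reactants: 9 2-ethynyl-5,6,7,8-tetramethoxychromen-4-one; 14 pentacarbonyl[methoxy(1-methoxyvinyl)carbene]chromium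
Product: 16 2-(2-hydroxy-4,5-dimethoxyphenyl)-5,6,7,8-tetramethoxychromen-4-one, via tricarbonylchromium arene complex 15 (not isolated)
Conditions: 14 (1.5 equiv), THF (0.05 M), 55 °C, Ar; then air, rt
Reagents that add atoms: none
Why: Thermal loss of one cis CO from the zerovalent chromium carbene 14 opens a site for alkyne 9, which inserts into the Cr=C bond (forming C5'–C6') to give an η3-vinylcarbene; CO insertion (forming C1'–C2') then gives an η4-dienylketene that cyclises and enolises to the chromium-bound phenol 15, from which air releases 16. The closest known reaction type is the Dötz benzannulation of alkenyl(methoxy)carbene chromium complexes with terminal alkynes, a class that includes α-alkoxyalkenyl carbenes such as the dihydropyranyl complex. Ring B is closed by six-electron electrocyclisation of the metal-bound dienylketene, which forms C2'–C3' as the last of the three new bonds. No stereocentre is created. The step needs the chromonyl group next to the new hydroxyl and a six-membered instead of a five-membered ring: the first is secured by the terminal alkyne, whose unsubstituted carbon bonds to the carbene carbon for steric reasons, the second by the methoxycarbene on chromium in THF at moderate temperature and dilution, which favours CO insertion over cyclopentannulation. The carbene methoxyl becomes the 5'-OMe, the vinyl methoxyl the 4'-OMe and the inserted CO the free 2'-OH carbon, so ring B should arrive with its phenol already distinguished from the two methyl ethers.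

**Step 8**
Reactants: 16 2-(2-hydroxy-4,5-dimethoxyphenyl)-5,6,7,8-tetramethoxychromen-4-one
Product: 17 Agehoustin F, 5-hydroxy-2-(2-hydroxy-4,5-dimethoxyphenyl)-6,7,8-trimethoxychromen-4-one
Conditions: BCl3, CH2Cl2, −78 → 0 °C; then H2O
Reagents that add atoms: none
Why: BCl3 binds the C4 carbonyl and cleaves only the peri 5-methyl ether through a six-membered boron chelate (chloride attacks the activated methyl), the standard selective 5-O-demethylation of polymethoxyflavones, while the unchelated ethers at C6, C7, C8, C4' and C5' should survive at low temperature.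

**Compound list**
1 | 1,2,3,4-tetramethoxybenzene | COc1ccc(OC)c(OC)c1OC | starting material
2 | 2,3,4,5-tetramethoxyphenyllithium | [Li]c1cc(OC)c(OC)c(OC)c1OC | intermediate
3 | dimethyl (2,3,4,5-tetramethoxyphenyl)boronate | COB(OC)c1cc(OC)c(OC)c(OC)c1OC | intermediate
4 | 2,3,4,5-tetramethoxyphenol | Oc1cc(OC)c(OC)c(OC)c1OC | intermediate
5 | 1-(2-hydroxy-3,4,5,6-tetramethoxyphenyl)ethanone | CC(=O)c1c(O)c(OC)c(OC)c(OC)c1OC | intermediate
6 | 1-(2-hydroxy-3,4,5,6-tetramethoxyphenyl)butane-1,3-dione | CC(=O)CC(=O)c1c(O)c(OC)c(OC)c(OC)c1OC | intermediate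
7 | 5,6,7,8-tetramethoxy-2-methylchromen-4-one | Cc1cc(=O)c2c(OC)c(OC)c(OC)c(OC)c2o1 | intermediate
8 | 5,6,7,8-tetramethoxy-4-oxo-4H-chromene-2-carbaldehyde | O=Cc1cc(=O)c2c(OC)c(OC)c(OC)c(OC)c2o1 | intermediate
9 | 2-ethynyl-5,6,7,8-tetramethoxychromen-4-one | C#Cc1cc(=O)c2c(OC)c(OC)c(OC)c(OC)c2o1 | intermediate
10 | methyl vinyl ether | COC=C | starting material
11 | chromium hexacarbonyl, Cr(CO)6 | O=C=[Cr](=C=O)(=C=O)(=C=O)(=C=O)=C=O | starting material
12 | 1-methoxyvinyllithium | [Li]C(=C)OC | intermediate
13 | lithium pentacarbonyl(2-methoxyacryloyl)chromate | [Li+].COC(=C)C([O-])=[Cr](=C=O)(=C=O)(=C=O)(=C=O)=C=O | intermediate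
14 | pentacarbonyl[methoxy(1-methoxyvinyl)carbene]chromium | COC(=C)C(OC)=[Cr](=C=O)(=C=O)(=C=O)(=C=O)=C=O | intermediate
15 | tricarbonylchromium complex of 16, Cr(CO)3 bound η6 to ring B | COc1cc(O)c(-c2cc(=O)c3c(OC)c(OC)c(OC)c(OC)c3o2)cc1OC.O=C=[Cr](=C=O)=C=O | intermediate
16 | 2-(2-hydroxy-4,5-dimethoxyphenyl)-5,6,7,8-tetramethoxychromen-4-one | COc1cc(O)c(-c2cc(=O)c3c(OC)c(OC)c(OC)c(OC)c3o2)cc1OC | intermediate
17 | Agehoustin F, 5-hydroxy-2-(2-hydroxy-4,5-dimethoxyphenyl)-6,7,8-trimethoxychromen-4-one | COc1cc(O)c(-c2cc(=O)c3c(O)c(OC)c(OC)c(OC)c3o2)cc1OC | target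

**Step count**
Total: 8 steps. Longest linear sequence: 7 steps (steps 1, 2, 3, 4, 5, 7, 8); step 6 is the side branch.

**Steps most likely to fail**

Step 7 (benzannulation). Insertion of the electron-poor, conjugated alkyne may be slower than thermal decay of the carbene. After insertion, the vinylcarbene may close without taking up CO (five-membered ring products). The chromone carbonyl may also bind chromium and divert the ketene. The fallback buys ring B instead of building it and sets out from acetophenone 5. Commercial 2-hydroxy-4,5-dimethoxybenzaldehyde would be benzylated (BnBr, K2CO3, DMF) to 2-(benzyloxy)-4,5-dimethoxybenzaldehyde F1. Claisen–Schmidt condensation of F1 with 5 (KOH, EtOH, rt) should give (E)-3-[2-(benzyloxy)-4,5-dimethoxyphenyl]-1-(2-hydroxy-3,4,5,6-tetramethoxyphenyl)prop-2-en-1-one F2. Oxidative cyclisation (cat. I2, DMSO, 120 °C) should give 2-[2-(benzyloxy)-4,5-dimethoxyphenyl]-5,6,7,8-tetramethoxychromen-4-one F3. Hydrogenolysis (H2, Pd/C, EtOAc) then returns to the route at 16.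

Step 5 (alkyne formation). Methoxide may add to C2 of the chromone and open ring C, or add in conjugate fashion to the new alkyne. The very electrophilic aldehyde may also be lost as hemiacetal-derived by-products before the diazophosphonate anion reacts. The fallback avoids alkoxide altogether and sets out from aldehyde 8. Dibromo-olefination (CBr4, PPh3, CH2Cl2, 0 °C) should give 2-(2,2-dibromovinyl)-5,6,7,8-tetramethoxychromen-4-one F4. Selective hydrogenolysis of the bromine trans to the chromone (Bu3SnH, cat. Pd(PPh3)4, a zerovalent palladium complex, toluene, rt) should give 2-[(Z)-2-bromovinyl]-5,6,7,8-tetramethoxychromen-4-one F5. Anti-elimination of HBr with Bu4NF in DMF then returns to the route at 9.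

Step 4 (methyl to formyl). The oxidation may stall, or run on to the carboxylic acid at the temperature it needs, and selenium residues may be carried into the base-sensitive next step. The fallback brings in the C2 carbon at the ester oxidation level and sets out from acetophenone 5, bypassing 7. Condensation with diethyl oxalate (NaOEt, EtOH, reflux; then HCl, EtOH) should give ethyl 5,6,7,8-tetramethoxy-4-oxo-4H-chromene-2-carboxylate F6. Selective reduction of the activated ester (NaBH4, MeOH, 0 °C) should give 2-(hydroxymethyl)-5,6,7,8-tetramethoxychromen-4-one F7. Oxidation with MnO2 in CH2Cl2 then returns to the route at 8.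

**Further compounds**
F1 | step 7 | 2-(benzyloxy)-4,5-dimethoxybenzaldehyde | COc1cc(OCc2ccccc2)c(C=O)cc1OC
F2 | step 7 | (E)-3-[2-(benzyloxy)-4,5-dimethoxyphenyl]-1-(2-hydroxy-3,4,5,6-tetramethoxyphenyl)prop-2-en-1-one | COc1cc(OCc2ccccc2)c(/C=C/C(=O)c2c(O)c(OC)c(OC)c(OC)c2OC)cc1OC
F3 | step 7 | 2-[2-(benzyloxy)-4,5-dimethoxyphenyl]-5,6,7,8-tetramethoxychromen-4-one | COc1cc(OCc2ccccc2)c(-c2cc(=O)c3c(OC)c(OC)c(OC)c(OC)c3o2)cc1OC
F4 | step 5 | 2-(2,2-dibromovinyl)-5,6,7,8-tetramethoxychromen-4-one | BrC(Br)=Cc1cc(=O)c2c(OC)c(OC)c(OC)c(OC)c2o1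
F5 | step 5 | 2-[(Z)-2-bromovinyl]-5,6,7,8-tetramethoxychromen-4-one | Br/C=C\c1cc(=O)c2c(OC)c(OC)c(OC)c(OC)c2o1
F6 | step 4 | ethyl 5,6,7,8-tetramethoxy-4-oxo-4H-chromene-2-carboxylate | CCOC(=O)c1cc(=O)c2c(OC)c(OC)c(OC)c(OC)c2o1
F7 | step 4 | 2-(hydroxymethyl)-5,6,7,8-tetramethoxychromen-4-one | OCc1cc(=O)c2c(OC)c(OC)c(OC)c(OC)c2o1
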